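The pyran ring is disconnected at O1–C8a, the aryl ether bond to the arene carbon that lies between the acyl-bearing C8 and the ring-fusion carbon C4a. Because a bromine already marks C8a, a Pd(OAc)2-catalysed intramolecular C–O coupling of a side-chain tertiary alcohol (the future O1 on the gem-dimethyl carbon C2) closes the ring in one operation, with no choice between phenolic oxygens. The precursor is a fully substituted bromoarene carrying the 3-phenylpropanoyl ketone, two silylated phenols and an (R)-configured 1-silyloxy-3-hydroxy-3-methylbutyl chain, whose stereocentre comes from a catalytic enantioselective methallylboration of the corresponding aldehyde. Global desilylation then gives the target.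

Key step: step 8

Assumption: (R)-TRIP is taken to direct addition to the Re face of aldehyde 7, as it does with simpler aryl aldehydes (the antipodal acid would be used if the sense were reversed), and 1 is taken to be a catalogue compound.

Step 1
Reactants: 1 5-bromo-1,3-dimethoxy-2-methylbenzene
Product: 2 5-bromo-2-methylbenzene-1,3-diol
Conditions: BBr3 (3 equiv), CH2Cl2, −78 °C to rt; then H2O
Reagents that add atoms: none
Why: BBr3 demethylation of aryl methyl ethers proceeds through aryloxyboron bromides that hydrolyse on work-up, and the aryl bromide and the ring methyl group are inert to it.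

Step 2
Reactants: 2 5-bromo-2-methylbenzene-1,3-diol; 3 3-phenylpropanoyl chloride
Product: 4 1-(6-bromo-2,4-dihydroxy-3-methylphenyl)-3-phenylpropan-1-one
Conditions: AlCl3 (3 equiv), PhNO2, rt to 50 °C; then ice, aq. HCl
Reagents that add atoms: none
Why: Friedel–Crafts C-acylation of a resorcinol (any aryl ester formed first undergoes Fries rearrangement under AlCl3) can give only one regioisomer, because the two free ring positions of 2 are equivalent by symmetry, each ortho to one hydroxyl and para to the other, and the new acyl group deactivates the ring against a second acylation.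

Step 3
Reactants: 4 1-(6-bromo-2,4-dihydroxy-3-methylphenyl)-3-phenylpropan-1-one
Product: 6 2-bromo-4,6-dihydroxy-5-methyl-3-(3-phenylpropanoyl)benzaldehyde, via α-chloro ether 5 (not isolated)
Conditions: Cl2CHOMe (1.2 equiv), TiCl4 (4 equiv), CH2Cl2, 0 °C to rt; then H2O, aq. HCl
Reagents that add atoms: dichloromethyl methyl ether, COC(Cl)Cl; water, O
Why: Rieche formylation should attack the only unsubstituted ring carbon, which is ortho to the free hydroxyl, para to the chelated hydroxyl and meta to the acyl group, and hydrolysis of the α-chloro ether on work-up releases the aldehyde; Vilsmeier conditions are avoided because they would condense at the ketone α-methylene.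

Step 4
Reactants: 6 2-bromo-4,6-dihydroxy-5-methyl-3-(3-phenylpropanoyl)benzaldehyde
Product: 7 2-bromo-4,6-bis[(tert-butyldimethylsilyl)oxy]-5-methyl-3-(3-phenylpropanoyl)benzaldehyde
Conditions: TBSCl (3 equiv), imidazole (6 equiv), DMAP (cat.), DMF, rt to 40 °C
Reagents that add atoms: tert-butyldimethylsilyl chloride, CC(C)(C)[Si](C)(C)Cl
Why: Imidazole-promoted silylation of phenols should cap both hydroxyls, each of which is acidic through conjugation to a carbonyl group, while the aldehyde and the ketone do not react with TBSCl.

Step 5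
Reactants: 7 2-bromo-4,6-bis[(tert-butyldimethylsilyl)oxy]-5-methyl-3-(3-phenylpropanoyl)benzaldehyde; 8 2-methylallylboronic acid pinacol ester
Product: 10 1-{6-bromo-2,4-bis[(tert-butyldimethylsilyl)oxy]-5-[(1R)-1-hydroxy-3-methylbut-3-en-1-yl]-3-methylphenyl}-3-phenylpropan-1-one, via pinacol borate ester 9 (not isolated)
Conditions: (R)-TRIP [(R)-3,3'-bis(2,4,6-triisopropylphenyl)-1,1'-binaphthyl-2,2'-diyl hydrogen phosphate] (5 mol %), toluene, −30 °C to 0 °C; then aq. NaHCO3
Reagents that add atoms: none
Why: In this chiral phosphoric acid-catalysed allylboration the acid hydrogen-bonds to a boronate oxygen and to the formyl hydrogen in a closed chair transition state, so the 2-methylallyl group is delivered to the Re face and the new carbinol centre is R under catalyst control, while the hindered ketone is left alone and the neutral borate intermediate offers no alkoxide that could take a silyl group from the neighbouring phenol oxygen.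

Step 6
Reactants: 10 1-{6-bromo-2,4-bis[(tert-butyldimethylsilyl)oxy]-5-[(1R)-1-hydroxy-3-methylbut-3-en-1-yl]-3-methylphenyl}-3-phenylpropan-1-one
Product: 11 1-{6-bromo-2,4-bis[(tert-butyldimethylsilyl)oxy]-5-[(1R)-1-[(tert-butyldimethylsilyl)oxy]-3-methylbut-3-en-1-yl]-3-methylphenyl}-3-phenylpropan-1-one
Conditions: TBSOTf (1.3 equiv), 2,6-lutidine (2.5 equiv), CH2Cl2, −40 °C to 0 °C
Reagents that add atoms: tert-butyldimethylsilyl trifluoromethanesulfonate, CC(C)(C)[Si](C)(C)OS(=O)(=O)C(F)(F)F
Why: Silyl triflate silylation with a non-nucleophilic pyridine base handles hindered secondary alcohols, only the O–H bond reacts so the stereocentre is untouched, and the buffered medium neither ionises the benzylic C–O bond nor protonates the alkene.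

Step 7
Reactants: 11 1-{6-bromo-2,4-bis[(tert-butyldimethylsilyl)oxy]-5-[(1R)-1-[(tert-butyldimethylsilyl)oxy]-3-methylbut-3-en-1-yl]-3-methylphenyl}-3-phenylpropan-1-one
Product: 12 1-{6-bromo-2,4-bis[(tert-butyldimethylsilyl)oxy]-5-[(1R)-1-[(tert-butyldimethylsilyl)oxy]-3-hydroxy-3-methylbutyl]-3-methylphenyl}-3-phenylpropan-1-one
Conditions: Co(acac)2 (20 mol %), PhSiH3 (2.5 equiv), O2 (1 atm), THF, rt
Reagents that add atoms: dioxygen, O=O
Why: In the Mukaiyama hydration, hydrogen-atom transfer from the Co–H species formed from Co(acac)2 and PhSiH3 to the terminal alkene carbon gives the tertiary radical, which is trapped by O2 and reduced to the alcohol, so the hydroxyl lands on the more substituted carbon under neutral conditions that tolerate the aryl bromide, the ketone and the silyl ethers.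

Step 8
Reactants: 12 1-{6-bromo-2,4-bis[(tert-butyldimethylsilyl)oxy]-5-[(1R)-1-[(tert-butyldimethylsilyl)oxy]-3-hydroxy-3-methylbutyl]-3-methylphenyl}-3-phenylpropan-1-one
Product: 13 1-{(4R)-4,5,7-tris[(tert-butyldimethylsilyl)oxy]-2,2,6-trimethyl-3,4-dihydro-2H-chromen-8-yl}-3-phenylpropan-1-one
Conditions: Pd(OAc)2 (5 mol %), 2-(di-tert-butylphosphino)-1,1'-binaphthyl (6 mol %), Cs2CO3 (1.5 equiv), toluene, 70 °C
Reagents that add atoms: none
Why: Pd(OAc)2 is reduced in the flask to a monoligated zerovalent palladium species that undergoes oxidative addition at C8a–Br, a bond made more reactive by the neighbouring C8 acyl group; carbonate-assisted exchange of bromide for the tethered tertiary alkoxide then gives a seven-membered aryl(alkoxo) divalent palladium chelate, and C–O reductive elimination forms O1–C8a. The closest known reaction type is the palladium-catalysed intramolecular etherification of aryl halides with tertiary alcohols that gives 2,2-dialkylchromans. The six-membered pyran ring closes by C(aryl)–O reductive elimination from that palladacycle (formally a 6-exo closure of the tether onto C8a), not by attack of a phenol, so no other fusion isomer can arise. No stereocentre is formed, and C4 keeps its R configuration because none of its bonds is touched and its silylated oxygen can neither bind palladium nor open a β-hydride pathway. The step needs chemoselectivity for C–O bond formation over hydrodebromination, which is secured by the absence of a carbinol hydrogen in the tertiary alkoxide, by the bulky di-tert-butylphosphine that speeds reductive elimination at the ortho-acylated aryl group, and by a mild, sparingly soluble base that should leave the aryl silyl ethers and the ketone alone.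

Step 9
Reactants: 13 1-{(4R)-4,5,7-tris[(tert-butyldimethylsilyl)oxy]-2,2,6-trimethyl-3,4-dihydro-2H-chromen-8-yl}-3-phenylpropan-1-one
Product: 14 1-[(4R)-4,5,7-trihydroxy-2,2,6-trimethyl-3,4-dihydro-2H-chromen-8-yl]-3-phenylpropan-1-one (the target)
Conditions: Bu4NF (4 equiv), AcOH (4 equiv), THF, 0 °C to rt
Reagents that add atoms: none
Why: Fluoride-driven desilylation should cleave the two aryl and the one secondary silyl ether, acetic acid keeps the liberated phenols protonated so that neither base-induced quinone methide formation nor acid ionisation of the electron-rich benzylic carbinol is expected, and C4 keeps its configuration because its C–O bond is never broken.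

Compound list

1 | 5-bromo-1,3-dimethoxy-2-methylbenzene | COc1cc(Br)cc(OC)c1C | starting material
2 | 5-bromo-2-methylbenzene-1,3-diol | Cc1c(O)cc(Br)cc1O | intermediate
3 | 3-phenylpropanoyl chloride | O=C(Cl)CCc1ccccc1 | starting material
4 | 1-(6-bromo-2,4-dihydroxy-3-methylphenyl)-3-phenylpropan-1-one | Cc1c(O)c(C(=O)CCc2ccccc2)c(Br)cc1O | intermediate
5 | 1-{6-bromo-5-[chloro(methoxy)methyl]-2,4-dihydroxy-3-methylphenyl}-3-phenylpropan-1-one (racemic at the chloro ether carbon, titanium-bound in the flask) | Cc1c(O)c(C(=O)CCc2ccccc2)c(Br)c(C(Cl)OC)c1O | intermediate (not isolated)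
6 | 2-bromo-4,6-dihydroxy-5-methyl-3-(3-phenylpropanoyl)benzaldehyde | Cc1c(O)c(C(=O)CCc2ccccc2)c(Br)c(C=O)c1O | intermediate
7 | 2-bromo-4,6-bis[(tert-butyldimethylsilyl)oxy]-5-methyl-3-(3-phenylpropanoyl)benzaldehyde | Cc1c(O[Si](C)(C)C(C)(C)C)c(C(=O)CCc2ccccc2)c(Br)c(C=O)c1O[Si](C)(C)C(C)(C)C | intermediate
8 | 2-methylallylboronic acid pinacol ester (4,4,5,5-tetramethyl-2-(2-methylallyl)-1,3,2-dioxaborolane) | CC(=C)CB1OC(C)(C)C(C)(C)O1 | starting material
9 | pinacol borate ester of alcohol 10 (O–B(pin) on the (R)-carbinol oxygen) | Cc1c(O[Si](C)(C)C(C)(C)C)c(C(=O)CCc2ccccc2)c(Br)c(c1O[Si](C)(C)C(C)(C)C)[C@H](OB2OC(C)(C)C(C)(C)O2)CC(C)=C | intermediate (not isolated)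
10 | 1-{6-bromo-2,4-bis[(tert-butyldimethylsilyl)oxy]-5-[(1R)-1-hydroxy-3-methylbut-3-en-1-yl]-3-methylphenyl}-3-phenylpropan-1-one | Cc1c(O[Si](C)(C)C(C)(C)C)c(C(=O)CCc2ccccc2)c(Br)c(c1O[Si](C)(C)C(C)(C)C)[C@H](O)CC(C)=C | intermediate
11 | 1-{6-bromo-2,4-bis[(tert-butyldimethylsilyl)oxy]-5-[(1R)-1-[(tert-butyldimethylsilyl)oxy]-3-methylbut-3-en-1-yl]-3-methylphenyl}-3-phenylpropan-1-one | Cc1c(O[Si](C)(C)C(C)(C)C)c(C(=O)CCc2ccccc2)c(Br)c(c1O[Si](C)(C)C(C)(C)C)[C@H](O[Si](C)(C)C(C)(C)C)CC(C)=C | intermediate
12 | 1-{6-bromo-2,4-bis[(tert-butyldimethylsilyl)oxy]-5-[(1R)-1-[(tert-butyldimethylsilyl)oxy]-3-hydroxy-3-methylbutyl]-3-methylphenyl}-3-phenylpropan-1-one | Cc1c(O[Si](C)(C)C(C)(C)C)c(C(=O)CCc2ccccc2)c(Br)c(c1O[Si](C)(C)C(C)(C)C)[C@H](O[Si](C)(C)C(C)(C)C)CC(C)(C)O | intermediate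
13 | 1-{(4R)-4,5,7-tris[(tert-butyldimethylsilyl)oxy]-2,2,6-trimethyl-3,4-dihydro-2H-chromen-8-yl}-3-phenylpropan-1-one | Cc1c(O[Si](C)(C)C(C)(C)C)c(C(=O)CCc2ccccc2)c2c(c1O[Si](C)(C)C(C)(C)C)[C@H](O[Si](C)(C)C(C)(C)C)CC(C)(C)O2 | intermediate
14 | 1-[(4R)-4,5,7-trihydroxy-2,2,6-trimethyl-3,4-dihydro-2H-chromen-8-yl]-3-phenylpropan-1-one | Cc1c(O)c(C(=O)CCc2ccccc2)c2c(c1O)[C@H](O)CC(C)(C)O2 | target

Total step count: 9
Longest linear sequence: 9 steps (1 to 14)

Steps most likely to fail

1. Step 8. The congested aryl(alkoxo)palladium intermediate may lose bromine by reduction faster than it undergoes C–O reductive elimination, or the carbonate may strip an aryl silyl group and so deactivate the arene. The fallback sets out from alkene 11 and puts the C8a oxygen on the arene before the ring is closed. Miyaura borylation (Pd(OAc)2, SPhos, B2pin2, KOAc, dioxane, 90 °C) would give the aryl pinacol boronate F1; transmetalation with the small boryl partner and C–B reductive elimination are less sensitive to the flanking groups than C–O elimination with a tertiary alkoxide. Oxidation (NaBO3·4H2O, THF/H2O, rt) would give the C8a phenol F2. A hydrogen-atom-transfer hydroalkoxylation (Co(salen) (cat.), N-fluoro-2,4,6-trimethylpyridinium tetrafluoroborate, (Me2SiH)2O, PhCF3, rt) would then add this phenol oxygen to the internal carbon of the 2-methylallyl alkene through the tertiary radical and cation, forming O1–C2 and returning to the route at 13. The fusion direction stays fixed because the only free phenol is the one that replaced the bromine.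

2. Step 5. Facial selectivity may be poor, or addition slow, because both positions ortho to the aldehyde are occupied. The fallback replaces catalyst control by reagent control and sets out from 7. B-(2-Methylallyl)diisopinocampheylborane F3 (Ipc groups from (−)-α-pinene), prepared from (+)-Ipc2BOMe and 2-methylallylmagnesium chloride in Et2O, would add at −78 °C to the Re face through a chair transition state and give the diisopinocampheylborinate F4. Ethanolamine would then release the alcohol without the basic peroxide work-up that would endanger the aryl silyl ethers, and the route is rejoined at 10.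

3. Step 3. Conversion may stall on the acyl-deactivated ring, or the electrophile may attack the side-chain phenyl ring. The fallback sets out from 4 and activates the nucleophile instead of the electrophile: magnesium-mediated ortho-formylation (MgCl2, Et3N, paraformaldehyde, MeCN, reflux). The magnesium phenoxide adds to formaldehyde only at the carbon ortho to its oxygen and gives the hydroxymethyl phenol F5 as its magnesium salt, which is oxidised in the same flask by hydride transfer to a second formaldehyde, returning to 6.

Further compounds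

F1 | step 8 | 1-{2,4-bis[(tert-butyldimethylsilyl)oxy]-5-[(1R)-1-[(tert-butyldimethylsilyl)oxy]-3-methylbut-3-en-1-yl]-3-methyl-6-(4,4,5,5-tetramethyl-1,3,2-dioxaborolan-2-yl)phenyl}-3-phenylpropan-1-one | Cc1c(O[Si](C)(C)C(C)(C)C)c(C(=O)CCc2ccccc2)c(B2OC(C)(C)C(C)(C)O2)c(c1O[Si](C)(C)C(C)(C)C)[C@H](O[Si](C)(C)C(C)(C)C)CC(C)=C
F2 | step 8 | 1-{2,4-bis[(tert-butyldimethylsilyl)oxy]-5-[(1R)-1-[(tert-butyldimethylsilyl)oxy]-3-methylbut-3-en-1-yl]-6-hydroxy-3-methylphenyl}-3-phenylpropan-1-one | Cc1c(O[Si](C)(C)C(C)(C)C)c(C(=O)CCc2ccccc2)c(O)c(c1O[Si](C)(C)C(C)(C)C)[C@H](O[Si](C)(C)C(C)(C)C)CC(C)=C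
F3 | step 5 | B-(2-methylallyl)diisopinocampheylborane (Ipc groups from (−)-α-pinene) | CC(=C)CB([C@H]1C[C@H]2C[C@@H]([C@@H]1C)C2(C)C)[C@H]1C[C@H]2C[C@@H]([C@@H]1C)C2(C)C
F4 | step 5 | diisopinocampheylborinate of alcohol 10 | Cc1c(O[Si](C)(C)C(C)(C)C)c(C(=O)CCc2ccccc2)c(Br)c(c1O[Si](C)(C)C(C)(C)C)[C@H](OB([C@H]1C[C@H]2C[C@@H]([C@@H]1C)C2(C)C)[C@H]1C[C@H]2C[C@@H]([C@@H]1C)C2(C)C)CC(C)=C
F5 | step 3 | 1-[6-bromo-2,4-dihydroxy-5-(hydroxymethyl)-3-methylphenyl]-3-phenylpropan-1-one | Cc1c(O)c(C(=O)CCc2ccccc2)c(Br)c(CO)c1O
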